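**Plan**

1. Numbering: pyrrole N4–C9a–C1–C2–C3; azepane N4, C5–C9, C9a; carbocycle C9a–C1–C12–C11–C10–C9; fused lactone C11–O–C14(=O)–C13(Me)–C12; pendant lactone C18(O)–C19–C20(Me)–C21(=O) on C3; ethyl on C10.
2. Cuts: ethyl back to vinyl. Then, in one stroke, C1–C12, the acyl C14–O bond and C10–C11. This leads to an (E)-allylboronate on C9 of a pyrroloazepine and to methyl (Z)-2-methyl-4-oxobut-2-enoate. Further cuts: the boronate carbons (cross-metathesis), C9–C9a (allene hydroarylation), C20–Me, and the pyrrole (Paal–Knorr).
3. Enabling feature: C12 is the β-carbon of an α-methylbutenolide (C11–O–C14–C13=C12) and lies 1,6 to the enamine-like β-carbon C1 of the pyrrole. C10(vinyl)–C11(O) is a homoallylic alcohol retron. One allyl transfer therefore builds the butenolide beside the pyrrole, and the pyrrole then closes the carbocycle on it.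
4. Ring order forward: pendant lactone (bought), pyrrole, azepane, fused lactone, carbocycle last (the last two in one flask).
5. Stereochemistry: C18 from the lactone acid of D-glutamic acid; C20 by trans alkylation; C9 by a chiral gold catalyst; C10/C11 by E geometry, chair transition state and (S)-TRIP; C12 by the tether (cis fusion); C13 by convex-face protonation.

Key step: step 11

Assumption: the sense of induction of the chiral acid (step 11) is assigned by analogy with its accepted model. If a test run shows the opposite sense, the mirror-image acid is used and nothing else changes. In step 7, the ligand enantiomer that gives the 9R product is chosen by trial.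

**Step 1**
Reactants: 1 N-(hex-5-yn-1-yl)phthalimide
Product: 2 N-(hepta-5,6-dien-1-yl)phthalimide
Conditions: (CH2O)n, Cy2NH, CuI (0.5 equiv), dioxane, reflux
Reagents that add atoms: formaldehyde (from paraformaldehyde) C=O
Why: Crabbé–Ma allenation, in which the copper acetylide undergoes a Mannich coupling and the propargylic amine fragments by 1,5-hydride shift to the terminal allene; the imide is inert and no stereocenter forms.

**Step 2**
Reactants: 2 N-(hepta-5,6-dien-1-yl)phthalimide
Product: 3 hepta-5,6-dien-1-amine
Conditions: N2H4·H2O, EtOH, 60 °C, under N2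
Reagents that add atoms: none
Why: Ing–Manske hydrazinolysis (Gabriel amine release) frees the primary amine, and exclusion of air prevents diimide reduction of the allene.

**Step 3**
Reactants: 4 (R)-5-oxooxolane-2-carboxylic acid
Product: 5 (R)-5-oxooxolane-2-carbonyl chloride
Conditions: (COCl)2, DMF (cat.), CH2Cl2, 0 °C to rt
Reagents that add atoms: oxalyl chloride ClC(=O)C(=O)Cl
Why: Acid chloride formation through the Vilsmeier-type chloroiminium salt runs without base, so the future C18 center is not enolised.

**Step 4**
Reactants: 5 (R)-5-oxooxolane-2-carbonyl chloride; 6 [2-(1,3-dioxolan-2-yl)ethyl]magnesium bromide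
Product: 7 (R)-5-[3-(1,3-dioxolan-2-yl)propanoyl]oxolan-2-one
Conditions: Fe(acac)3 (3 mol %), THF, −78 °C
Reagents that add atoms: none
Why: Iron-catalysed acylation of a Grignard reagent by an acid chloride (Kumada-type cross-coupling) is much faster at −78 °C than addition to the lactone or to the new ketone, and the cold, short contact should leave C18 intact.

**Step 5**
Reactants: 7 (R)-5-[3-(1,3-dioxolan-2-yl)propanoyl]oxolan-2-one; 3 hepta-5,6-dien-1-amine
Product: 9 (R)-5-[1-(hepta-5,6-dien-1-yl)-1H-pyrrol-2-yl]oxolan-2-one, via keto aldehyde 8 (not isolated)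
Conditions: Amberlyst-15, THF/H2O (10:1), 40 °C; filter; add 3, AcOH (10 mol %), rt
Reagents that add atoms: none
Why: Acetal hydrolysis followed by a Paal–Knorr pyrrole synthesis turns the former carboxyl carbon of 4 into C3, and the near-neutral second stage at room temperature should neither enolise nor ionise C18.

**Step 6**
Reactants: 9 (R)-5-[1-(hepta-5,6-dien-1-yl)-1H-pyrrol-2-yl]oxolan-2-one
Product: 10 (3S,5R)-5-[1-(hepta-5,6-dien-1-yl)-1H-pyrrol-2-yl]-3-methyloxolan-2-one (methyl trans to pyrrolyl)
Conditions: LDA (1.05 equiv), THF, −78 °C; MeI, −78 to −40 °C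
Reagents that add atoms: iodomethane CI
Why: In this lactone enolate alkylation MeI should approach the face opposite the C18 pyrrolyl group, which sets C20 as S (trans-3,5).

**Step 7**
Reactants: 10 (3S,5R)-5-[1-(hepta-5,6-dien-1-yl)-1H-pyrrol-2-yl]-3-methyloxolan-2-one
Product: 11 (3S,5R)-5-[(9R)-9-ethenyl-6,7,8,9-tetrahydro-5H-pyrrolo[1,2-a]azepin-3-yl]-3-methyloxolan-2-one
Conditions: (DTBM-MeO-BIPHEP)(AuCl)2 (2.5 mol %, using the enantiomer that gives (9R)-11), AgBF4 (5 mol %), toluene, −10 °C to rt, 0.01 M
Reagents that add atoms: none
Why: In this intramolecular exo-hydroarylation of an allene under monovalent gold catalysis, the free α-carbon C9a attacks the gold-bound proximal allene carbon 7-exo and protodeauration leaves the vinyl group; the chiral bisphosphine chooses the allene face to set C9 as R, and any 9S material is a diastereomer that can be removed.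

**Step 8**
Reactants: 11 (3S,5R)-5-[(9R)-9-ethenyl-6,7,8,9-tetrahydro-5H-pyrrolo[1,2-a]azepin-3-yl]-3-methyloxolan-2-one; 12 allylboronic acid pinacol ester
Product: 13 (3S,5R)-3-methyl-5-{(9R)-9-[(E)-3-(4,4,5,5-tetramethyl-1,3,2-dioxaborolan-2-yl)prop-1-en-1-yl]-6,7,8,9-tetrahydro-5H-pyrrolo[1,2-a]azepin-3-yl}oxolan-2-one
Conditions: second-generation Hoveyda–Grubbs catalyst (5 mol %), 12 (3 equiv), CH2Cl2, 40 °C
Reagents that add atoms: none
Why: In this olefin cross-metathesis of a branched terminal alkene with allyl pinacol boronate, the branching at C9 suppresses homodimerisation and should favour the E-alkene, and C9 is untouched.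

**Step 9**
Reactants: 14 3-methylfuran-2-carboxylic acid
Product: 15 5-hydroxy-3-methylfuran-2(5H)-one (racemic lactol)
Conditions: O2, rose bengal, visible light, MeOH, 0 °C
Reagents that add atoms: oxygen O=O
Why: Singlet-oxygen [4+2] cycloaddition to the furan and decarboxylative fragmentation of the endoperoxide give the hydroxybutenolide, and the site of the lost carboxyl group fixes the lactone carbonyl next to the methyl-bearing carbon.

**Step 10**
Reactants: 15 5-hydroxy-3-methylfuran-2(5H)-one
Product: 16 methyl (Z)-2-methyl-4-oxobut-2-enoate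
Conditions: TMSCHN2, toluene/MeOH, 0 °C
Reagents that add atoms: (trimethylsilyl)diazomethane C[Si](C)(C)C=[N+]=[N-]
Why: Diazoalkane esterification traps the ring-opened carboxylic acid tautomer as the normal ester under neutral conditions, so the Z geometry inherited from the ring is kept.

**Step 11**
Reactants: 13 (E)-allylboronate; 16 methyl (Z)-2-methyl-4-oxobut-2-enoate (1.05 equiv)
Product: 19 (9R,10R,11S,12R,13R,18R,20S)-pentacycle with the complete target skeleton and an ethenyl group on C10, via homoallylic pinacol borate 17 (not isolated), via butenolide 18 (not isolated)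
Conditions: (S)-TRIP [(S)-3,3'-bis(2,4,6-triisopropylphenyl)-1,1'-binaphthyl-2,2'-diyl hydrogen phosphate] (10 mol %), 4 Å MS, toluene, −30 °C to rt; then Sc(OTf)3 (20 mol %), MeCN, 0 °C to rt
Reagents that add atoms: none
Why: The phosphoric acid hydrogen-bonds to a boronate oxygen of 13 and to the formyl group of 16, the allyl unit is transferred through a closed six-membered chair (C10–C11 bond, the double bond moves out to become the vinyl group on C10), the borate oxygen of 17 acylates itself on the cis-placed methyl ester with loss of MeOBpin to give butenolide 18, and Sc(OTf)3 bound to the butenolide carbonyl triggers attack of pyrrole C1 on C12, loss of the C1 proton and ketonisation at C13. The closest known reaction types are the chiral phosphoric acid catalysed allylboration of aldehydes with γ-substituted (E)-allyl pinacol boronates, the allylboration–lactonisation of formyl esters and the Lewis acid catalysed intramolecular Friedel–Crafts conjugate addition of pyrroles to unsaturated carbonyl compounds. The fused lactone closes 5-exo-trig at the ester carbonyl and the carbocycle closes last, 6-exo-trig at C12, through a chair-like array in which C8, the vinyl group and the C11 oxygen are all equatorial. C10 and C11: the E geometry in the chair fixes their anti relation (vinyl and oxygen trans on the new ring), and (S)-TRIP chooses the aldehyde face and with it the face of the allyl unit, which should override the weak bias of C9 across an E-alkene. C12: the short tether C9a–C9–C10 lets C1 reach only the butenolide face that carries C10, so the ring fusion must be cis; C13: the enol is protonated from the convex face, which leaves the hydrogens on C11, C12 and C13 cis and the methyl group on the concave face as in the target. The step needs chemoselectivity (the boronate adds only to the aldehyde, not to the enoate or the lactones), site selectivity on the pyrrole (both α-carbons are substituted and C2 cannot reach C12) and mildness toward the ionisable C18–O bond, which catalytic Sc(OTf)3 at or below room temperature should respect.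

**Step 12**
Reactants: 19 pentacycle with an ethenyl group on C10
Product: 20 target CNP0232452.4 (9R,10R,11S,12R,13R,18R,20S)
Conditions: RhCl(PPh3)3 (5 mol %), H2 (1 atm), toluene/EtOH, rt
Reagents that add atoms: none
Why: Homogeneous hydrogenation with RhCl(PPh3)3 saturates only the monosubstituted alkene and, being neutral, should cause neither hydrogenolysis of the pyrrolylic C18–O bond nor epimerisation at C13.

**Compound list**

1 | N-(hex-5-yn-1-yl)phthalimide | C#CCCCCN1C(=O)c2ccccc2C1=O | starting material
2 | N-(hepta-5,6-dien-1-yl)phthalimide | C=C=CCCCCN1C(=O)c2ccccc2C1=O | intermediate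
3 | hepta-5,6-dien-1-amine | C=C=CCCCCN | intermediate
4 | (R)-5-oxooxolane-2-carboxylic acid | OC(=O)[C@H]1CCC(=O)O1 | starting material
5 | (R)-5-oxooxolane-2-carbonyl chloride | ClC(=O)[C@H]1CCC(=O)O1 | intermediate
6 | [2-(1,3-dioxolan-2-yl)ethyl]magnesium bromide | Br[Mg]CCC1OCCO1 | starting material
7 | (R)-5-[3-(1,3-dioxolan-2-yl)propanoyl]oxolan-2-one | O=C(CCC1OCCO1)[C@H]1CCC(=O)O1 | intermediate
8 | (R)-4-oxo-4-(5-oxooxolan-2-yl)butanal | O=CCCC(=O)[C@H]1CCC(=O)O1 | intermediate
9 | (R)-5-[1-(hepta-5,6-dien-1-yl)-1H-pyrrol-2-yl]oxolan-2-one | C=C=CCCCCn1cccc1[C@H]1CCC(=O)O1 | intermediate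
10 | (3S,5R)-5-[1-(hepta-5,6-dien-1-yl)-1H-pyrrol-2-yl]-3-methyloxolan-2-one | C=C=CCCCCn1cccc1[C@H]1C[C@H](C)C(=O)O1 | intermediate
11 | (3S,5R)-5-[(9R)-9-ethenyl-6,7,8,9-tetrahydro-5H-pyrrolo[1,2-a]azepin-3-yl]-3-methyloxolan-2-one | C=C[C@H]1CCCCn2c1ccc2[C@H]1C[C@H](C)C(=O)O1 | intermediate
12 | allylboronic acid pinacol ester | C=CCB1OC(C)(C)C(C)(C)O1 | starting material
13 | (E)-allylboronate on C9 of the pyrroloazepine (9R,18R,20S) | CC1(C)OB(C/C=C/[C@H]2CCCCn3c2ccc3[C@H]2C[C@H](C)C(=O)O2)OC1(C)C | intermediate
14 | 3-methylfuran-2-carboxylic acid | Cc1ccoc1C(=O)O | starting material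
15 | 5-hydroxy-3-methylfuran-2(5H)-one | CC1=CC(O)OC1=O | intermediate
16 | methyl (Z)-2-methyl-4-oxobut-2-enoate | COC(=O)/C(C)=C\C=O | intermediate
17 | methyl (2Z,4S,5R)-2-methyl-4-(pinacolboryloxy)-5-(pyrroloazepin-9-yl)hepta-2,6-dienoate (9R,18R,20S) | C=C[C@@H]([C@H](OB1OC(C)(C)C(C)(C)O1)/C=C(/C)C(=O)OC)[C@H]1CCCCn2c1ccc2[C@H]1C[C@H](C)C(=O)O1 | intermediate
18 | (5S)-3-methyl-5-[(1R)-1-(pyrroloazepin-9-yl)prop-2-en-1-yl]furan-2(5H)-one (9R,18R,20S) | C=C[C@@H]([C@@H]1OC(=O)C(C)=C1)[C@H]1CCCCn2c1ccc2[C@H]1C[C@H](C)C(=O)O1 | intermediate
19 | pentacycle with an ethenyl group on C10 (9R,10R,11S,12R,13R,18R,20S) | C=C[C@H]1[C@@H]2OC(=O)[C@H](C)[C@@H]2c2cc([C@H]3C[C@H](C)C(=O)O3)n3c2[C@@H]1CCCC3 | intermediate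
20 | CNP0232452.4 | CC[C@H]1[C@@H]2OC(=O)[C@H](C)[C@@H]2c2cc([C@H]3C[C@H](C)C(=O)O3)n3c2[C@@H]1CCCC3 | target

**Step count**

Total step count: 12.
Longest linear sequence: 8 (steps 3, 4, 5, 6, 7, 8, 11, 12).

**Steps most likely to fail**

**Step 11.** Two things may go wrong:
- Catalyst control over the face of the allyl unit next to C9 may be incomplete.
- The conjugate addition onto the α-methylated butenolide may be slow. Lewis acid induced ionisation of the pyrrolylic C18–O bond, with epimerisation at C18, could then compete.

The fallback sets out from 18, which is isolated when the scandium salt is left out, and comes back at 20. It proceeds as follows: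
- Hydrogenation with RhCl(PPh3)3 saturates only the vinyl group and gives the ethyl butenolide F1.
- An intramolecular oxidative C–H alkenylation follows (Fujiwara–Moritani reaction with divalent palladium: Pd(OAc)2, ethyl nicotinate, O2, tert-amyl alcohol, 80 °C). It palladates C1, inserts the butenolide double bond 6-exo on the face that carries C10, and eliminates a methyl hydrogen. This gives the α-methylene lactone F2.
- Hydrogenation of the exocyclic double bond from the convex face (RhCl(PPh3)3, H2, 4 atm) sets C13 and gives 20.

**Step 7.** Closure of the seven-membered ring may be slow, which lets oligomerisation of the allene compete. Facial selectivity at a terminal allene far from the ligand pocket may also be poor. The fallback sets out from 7 and comes back at 11: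
- The same acetal hydrolysis, then Paal–Knorr condensation with commercial hex-5-en-1-amine, gives the N-hexenylpyrrole lactone F3.
- LDA and MeI give the trans-methyl lactone F4.
- Cross-metathesis with (Z)-but-2-ene-1,4-diyl dimethyl dicarbonate gives the (E)-allylic carbonate F5.
- An intramolecular asymmetric allylic alkylation with monovalent iridium follows ([Ir(cod)Cl]2, a BINOL-derived bis(1-phenylethyl)amine phosphoramidite, THF, 50 °C). C9a attacks the substituted terminus of the π-allyl complex and gives the branched product 11.

**Step 8.** E selectivity may be incomplete, which would pass into the syn diastereomer in step 11. Boron may also be lost on purification. The fallback sets out from 11 and comes back at 13: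
- Cross-metathesis with (Z)-but-2-ene-1,4-diyl diacetate gives the allylic acetate F6, whose geometry is not critical.
- Miyaura-type allylic borylation with zerovalent palladium (Pd2(dba)3, B2pin2, DMSO, 50 °C) passes through the equilibrating π-allyl complex and converges on the linear (E)-boronate 13.

**Further compounds**

F1 | step 11 | (5S)-3-methyl-5-[(1R)-1-(pyrroloazepin-9-yl)propyl]furan-2(5H)-one (9R,18R,20S) | CC[C@@H]([C@@H]1OC(=O)C(C)=C1)[C@H]1CCCCn2c1ccc2[C@H]1C[C@H](C)C(=O)O1
F2 | step 11 | 13-methylidene pentacycle (α-methylene fused lactone, 9R,10R,11S,12S,18R,20S) | CC[C@H]1[C@@H]2OC(=O)C(=C)[C@@H]2c2cc([C@H]3C[C@H](C)C(=O)O3)n3c2[C@@H]1CCCC3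
F3 | step 7 | (R)-5-[1-(hex-5-en-1-yl)-1H-pyrrol-2-yl]oxolan-2-one | C=CCCCCn1cccc1[C@H]1CCC(=O)O1
F4 | step 7 | (3S,5R)-5-[1-(hex-5-en-1-yl)-1H-pyrrol-2-yl]-3-methyloxolan-2-one | C=CCCCCn1cccc1[C@H]1C[C@H](C)C(=O)O1
F5 | step 7 | methyl (E)-7-{2-[(2R,4S)-4-methyl-5-oxooxolan-2-yl]-1H-pyrrol-1-yl}hept-2-en-1-yl carbonate | COC(=O)OC/C=C/CCCCn1cccc1[C@H]1C[C@H](C)C(=O)O1
F6 | step 8 | (E)-3-{(9R)-3-[(2R,4S)-4-methyl-5-oxooxolan-2-yl]-6,7,8,9-tetrahydro-5H-pyrrolo[1,2-a]azepin-9-yl}prop-2-en-1-yl acetate | CC(=O)OC/C=C/[C@H]1CCCCn2c1ccc2[C@H]1C[C@H](C)C(=O)O1
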